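The numbers in the tables were generated by integration for an exercise, and the scatter is random.

Count the half-lives of the starting material that fit into each flask's time.

| setting | violet | red | blue | cedar | birch | ash | oak | elm |
|---|---|---|---|---|---|---|---|---|
| starting material | 0.25 M | 0.25 M | 0.25 M | 0.25 M | 0.25 M | 0.25 M | 0.25 M | 0.25 M |
| reagent | 0.275 M | 0.275 M | 0.275 M | 0.275 M | 0.275 M | 0.275 M | 0.275 M | 0.275 M |
| free catalyst | 12 mM | 12 mM | 12 mM | 12 mM | 12 mM | 12 mM | 12 mM | 12 mM |
| added ligand | 6.2 mM | 17 mM | 44 mM | 8.0 mM | 10 mM | 15 mM | 25 mM | 40 mM |
| remark | run made earlier | run made earlier | run made earlier |  |  |  |  |  |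
| time |  |  |  | 5.0 h | 5.0 h | 5.0 h | 5.0 h | 5.0 h |

| run | time / h | product / % | starting material / % |
|---|---|---|---|
| violet | 0.417 | 31.2 | 68.6 |
| violet | 0.833 | 50.0 | 49.1 |
| violet | 1.33 | 65.1 | 34.4 |
| violet | 2.50 | 85.6 | 13.9 |
| violet | 5.00 | 98.1 | 2.5 |
| red | 1.00 | 40.9 | 59.0 |
| red | 2.00 | 58.5 | 41.2 |
| red | 3.00 | 71.2 | 28.8 |
| red | 4.00 | 79.9 | 20.6 |
| red | 5.00 | 86.2 | 13.9 |
| blue | 0.417 | 14.3 | 84.9 |
| blue | 0.833 | 19.6 | 80.4 |
| blue | 1.33 | 24.1 | 75.6 |
| blue | 2.50 | 34.3 | 65.8 |
| blue | 5.00 | 52.0 | 48.6 |

(each reading ± 0.3 percentage points)

- what was read earlier has a scatter of 0.3 percentage points, one standard deviation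
- what may be going on: free catalyst + added ligand <-> idle complex; reagent + catalyst intermediate A <-> catalyst intermediate B; catalyst intermediate B -> free catalyst + product; starting material + free catalyst -> catalyst intermediate A
- "hardly changes" means that all values lie within two and a half points (for a concentration: within two and a half percent of the largest)

* [product] at the end for cedar, birch, ash, oak, elm, in this order
* how that number moves from the first to the last of them (hardly changes / falls, then rises / rises all the way / rises, then falls / falls all the way)

In the round that may be running, free catalyst takes up starting material to give catalyst intermediate A, reagent turns that into catalyst intermediate B, and B gives product and free catalyst again. Added ligand can hold free catalyst as idle complex. We follow elm in slow motion through the blue run, whose 44 mM of added ligand lies close to elm's 40 mM.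

In the first instants the 12 mM of catalyst is charged free. Over the first 0.417 h the blue run loses starting material at 0.362 /h of its charge, faster than the 0.0688 /h of its last stretch. So we read that added ligand is meanwhile drawing catalyst away into idle complex.

In the middle the red run's starting material falls by about a constant fraction per hour, a pseudo-first-order decay. The blue readings from 2.50 h to 5.00 h give 5.72 h. This steady half-life, the time in which the starting material halves once the rush is over, is what we carry. The red run reads 1.92 h and the violet run 0.895 h, so it lengthens with added ligand, and we expect the row to fall all the way. Drawn straight between the red and blue runs, it comes to 5.16 h for elm. Drawn straight between the violet and red runs, it comes to 1.07 h for cedar, which then holds 4.67 half-lives.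

For the end, the blue run's steady line, carried back to the start, begins at 89.1%, and that is what the rush leaves. Elm's 5.0 h holds 0.970 half-lives, so we expect 45.5% of the starting material left and 0.136 M of product. Starting material is the limiting reagent, 0.25 M against 0.275 M of reagent, and elm is still running at its end.

The forecast, holding that “the catalyst starts free and is slowly tied up by ligand”, gives 0.241 M, 0.237 M, 0.22 M, 0.181 M and 0.136 M, and says the number falls all the way.

The flasks give 0.242 M, 0.237 M, 0.222 M, 0.184 M and 0.138 M: the number falls all the way.

    free catalyst + added ligand ⇌ idle complex (K = 300 /M, k = 0.0670 /M/s)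
    reagent + catalyst intermediate A ⇌ catalyst intermediate B (K = 140 /M, k = 0.100 /M/s)
    catalyst intermediate B → free catalyst + product (k = 2.10 /s)
    starting material + free catalyst → catalyst intermediate A (k = 0.0320 /M/s)

Elm's 5.0 h stands against a steady half-life of 5.16 h, built on the blue run's 5.72 h, and 45% of its starting material is left at that time, while at 50.0 h, which is 9.69 such half-lives, product stands at 99.9%. Oak, with 25 mM of added ligand, gets 3.04 h from the same line and 1.64 half-lives, which from the red run's offset of 84.7% counts down to 27.1%, and the starting material left in oak is 26%.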